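Numbering: the flavanone half is O1/C2/C3/C4 (pyranone ring C fused to ring A, ring B on C2) and the flavone half is O1''/C2''/C3''/C4'' (ring C'' fused to ring A'', ring B'' on C2''). The enabling feature is the chain O=C4–C3–C3''–C4''=O: the two ring carbonyls are 1,4-related through the inter-unit bond C3–C3'', a polarity-mismatched pattern that arises directly when an acyl anion at C4 adds to C3 of a C3=C3''–C4''=O enone.
Retrosynthetic cuts, in order: the six O–benzyl bonds; O1''–C2'' and C2''–C3'' (ring C'' back to a C3'' methylene ketone plus an aroyl chloride); C3–C4 (ring C, carbene-catalysed closure); C3=C3'' (cross-metathesis); O1–C2 (allylic etherification).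
Forward: one dibenzylated phloroglucinaldehyde supplies both A rings. It is O-allylated to form O1–C2, and the alkene is extended to the aryl enone. Ring C closes first (C3–C4), then C3'' is aroylated and ring C'' closes by dehydration, and global debenzylation ends the route.
Stereochemistry: C2 (S) comes from the chiral iridium–phosphoramidite catalyst. C3 (R) is relayed from C2 in the ring closure and is also the thermodynamic 2,3-trans (diequatorial) arrangement.
Key step: step 10

Assumption: the phosphoramidite of step 8 is written as its (Sa,S,S) antipode; the sense of induction is to be verified on 11, and the equally available (Ra,R,R) antipode is used instead should the opposite ether arise, with no other change to the route.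

Step 1
Reactants: 1 2,4,6-trihydroxybenzaldehyde
Product: 2 2,4-bis(benzyloxy)-6-hydroxybenzaldehyde
Conditions: BnBr (2.05 equiv), K2CO3 (2.2 equiv), DMF, 0 °C → rt
Reagents that add atoms: benzyl bromide, BrCc1ccccc1
Why: Williamson etherification with the bromide limited to two equivalents: the 4-OH and one ortho OH are alkylated, while the remaining ortho OH is held in a strong hydrogen bond to the formyl oxygen and stays free.

Step 2
Reactants: 2 2,4-bis(benzyloxy)-6-hydroxybenzaldehyde
Product: 3 2,4-bis(benzyloxy)-6-(methoxymethoxy)benzaldehyde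
Conditions: MOMCl (1.5 equiv), i-Pr2NEt (2 equiv), CH2Cl2, 0 °C → rt
Reagents that add atoms: chloromethyl methyl ether, COCCl
Why: Standard MOM protection (O-alkylation with an α-chloro ether) of the chelated phenol, chosen because this acetal survives Grignard, metathesis, carbene and magnesium/amine conditions and is the one group that mild acid removes in step 13.

Step 3
Reactants: 3 2,4-bis(benzyloxy)-6-(methoxymethoxy)benzaldehyde
Product: 4 (±)-1-[2,4-bis(benzyloxy)-6-(methoxymethoxy)phenyl]prop-2-en-1-ol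
Conditions: CH2=CHMgBr (1.3 equiv), THF, −78 → 0 °C; aq. NH4Cl
Reagents that add atoms: vinylmagnesium bromide, C=C[Mg]Br
Why: 1,2-Addition of a vinyl Grignard reagent to a non-enolisable aromatic aldehyde; the carbinol centre is formed racemic and is erased in step 4.

Step 4
Reactants: 4 (±)-1-[2,4-bis(benzyloxy)-6-(methoxymethoxy)phenyl]prop-2-en-1-ol
Product: 5 1-[2,4-bis(benzyloxy)-6-(methoxymethoxy)phenyl]prop-2-en-1-one
Conditions: activated MnO2 (15 equiv), CH2Cl2, rt
Reagents that add atoms: none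
Why: MnO2 oxidation of an alcohol that is both allylic and benzylic, neutral enough for the MOM acetal and for the polymerisation-prone vinyl ketone, which is used without storage.

Step 5
Reactants: 6 4-(benzyloxy)benzaldehyde
Product: 7 ethyl (E)-3-[4-(benzyloxy)phenyl]prop-2-enoate
Conditions: (EtO)2P(O)CH2CO2Et (1.1 equiv), NaH (1.1 equiv), THF, 0 °C → rt
Reagents that add atoms: triethyl phosphonoacetate, CCOC(=O)CP(=O)(OCC)OCC
Why: Horner–Wadsworth–Emmons olefination of an aromatic aldehyde with a stabilised phosphonate anion, which is reliably E-selective.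

Step 6
Reactants: 7 ethyl (E)-3-[4-(benzyloxy)phenyl]prop-2-enoate
Product: 8 (E)-3-[4-(benzyloxy)phenyl]prop-2-en-1-ol
Conditions: i-Bu2AlH (2.3 equiv), CH2Cl2, −78 °C; aq. potassium sodium tartrate
Reagents that add atoms: none
Why: 1,2-Reduction of the α,β-unsaturated ester with two hydride equivalents of i-Bu2AlH stops at the allylic alcohol and leaves the E alkene and the benzyl ether untouched.

Step 7
Reactants: 8 (E)-3-[4-(benzyloxy)phenyl]prop-2-en-1-ol
Product: 9 (E)-3-[4-(benzyloxy)phenyl]prop-2-en-1-yl methyl carbonate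
Conditions: ClCO2Me (1.3 equiv), pyridine (2 equiv), CH2Cl2, 0 °C
Reagents that add atoms: methyl chloroformate, COC(=O)Cl
Why: O-Acylation with a chloroformate turns the alcohol into the carbonate leaving group needed for metal-catalysed allylic substitution.

Step 8
Reactants: 2 2,4-bis(benzyloxy)-6-hydroxybenzaldehyde; 9 (E)-3-[4-(benzyloxy)phenyl]prop-2-en-1-yl methyl carbonate
Product: 11 2,4-bis(benzyloxy)-6-({(1S)-1-[4-(benzyloxy)phenyl]prop-2-en-1-yl}oxy)benzaldehyde, via lithium aryloxide 10 (not isolated)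
Conditions: 2, LiOt-Bu (1.0 equiv), THF, 0 °C; then 9, [Ir(cod)Cl]2 (2 mol%), (Sa,S,S)-O,O'-(1,1'-binaphthalene-2,2'-diyl) N,N-bis(1-phenylethyl)phosphoramidite (4 mol%; pre-activated with n-PrNH2, volatiles removed), THF, rt
Reagents that add atoms: none
Why: Iridium-catalysed asymmetric allylic etherification of a linear cinnamyl carbonate with a lithium aryloxide: the cyclometalated iridium–phosphoramidite complex ionises 9 to an η3-allyl species that is attacked at its aryl-bearing terminus (electron-rich cinnamyl units favour the branched ether), and the ligand selects the face, which sets C2 as S.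

Step 9
Reactants: 11 2,4-bis(benzyloxy)-6-({(1S)-1-[4-(benzyloxy)phenyl]prop-2-en-1-yl}oxy)benzaldehyde; 5 1-[2,4-bis(benzyloxy)-6-(methoxymethoxy)phenyl]prop-2-en-1-one
Product: 12 2,4-bis(benzyloxy)-6-({(1S,2E)-1-[4-(benzyloxy)phenyl]-4-[2,4-bis(benzyloxy)-6-(methoxymethoxy)phenyl]-4-oxobut-2-en-1-yl}oxy)benzaldehyde
Conditions: 5 (2 equiv), second-generation Hoveyda–Grubbs catalyst RuCl2(H2IMes)(=CH-C6H4-2-Oi-Pr) (5–10 mol%), 1,4-benzoquinone (10 mol%), CH2Cl2, 40 °C
Reagents that add atoms: none
Why: Olefin cross-metathesis between a hindered terminal alkene and an electron-poor vinyl ketone, neither of which homodimerises readily, gives the E-enone under thermodynamic control while the aldehyde, the ethers and C2 are untouched and benzoquinone suppresses hydride-induced double-bond migration.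

Step 10
Reactants: 12 2,4-bis(benzyloxy)-6-({(1S,2E)-1-[4-(benzyloxy)phenyl]-4-[2,4-bis(benzyloxy)-6-(methoxymethoxy)phenyl]-4-oxobut-2-en-1-yl}oxy)benzaldehyde
Product: 14 (2S,3R)-5,7-bis(benzyloxy)-2-[4-(benzyloxy)phenyl]-3-{2-[2,4-bis(benzyloxy)-6-(methoxymethoxy)phenyl]-2-oxoethyl}chroman-4-one (2,3-trans), via 2,3-cis epimer 13 (not isolated)
Conditions: 2-(pentafluorophenyl)-6,7-dihydro-5H-pyrrolo[2,1-c][1,2,4]triazol-2-ium tetrafluoroborate (20 mol%), i-Pr2NEt (1.0 equiv), degassed toluene (0.05 M), rt → 40 °C, stirring continued until 13 has drained into 14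
Reagents that add atoms: none
Why: i-Pr2NEt frees a little triazolylidene, which adds to the formyl carbon C4 of 12; a proton shift gives the enaminol acyl-anion equivalent, this attacks C3 (the β-carbon of the tethered E-enone), the C3''–C4'' enolate is protonated at C3'' and the alkoxide expels the carbene, releasing the C4/C4'' 1,4-diketone. The closest known reaction type is the intramolecular Stetter reaction of salicylaldehyde-derived γ-aryloxy enoates and enones to 3-substituted chroman-4-ones, which also tolerates a substituent on the tether carbon next to oxygen. Ring C closes 6-exo-trig (C4, C4a, C8a, O1, C2 and C3 in the ring, C3'' outside it). The only new stereocentre, C3, is governed by C2: in the chair-like closure the C2 aryl group lies pseudo-equatorial because an axial aryl would collide with the azolium-bearing C4, the enone arm is pseudo-equatorial as well, which leads to trans 14, and since C3–H stays enolisable the minor cis epimer 13 converges on the diequatorial isomer under the amine. The step needs carbene chemistry to outrun base chemistry at the acidic C2–H (double-bond migration, racemisation): the pentafluorophenyl triazolium is acidic enough for a tertiary amine in toluene so no strong base is present, its small bicyclic frame fits between the two ortho oxygens, and its electron-poor aryl group speeds the slow proton shift on this electron-rich aldehyde. The acceptor stays reactive because its two ortho substituents twist the trioxygenated ring out of conjugation with C4''=O, and the aryl ketone offers no competing enolisable position.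

Step 11
Reactants: 15 4-(benzyloxy)benzoic acid
Product: 16 4-(benzyloxy)benzoyl chloride
Conditions: (COCl)2 (1.3 equiv), DMF (cat.), CH2Cl2, 0 °C → rt; evaporate
Reagents that add atoms: oxalyl chloride, O=C(Cl)C(=O)Cl
Why: Formamide-catalysed conversion of a benzoic acid into its chloride with oxalyl chloride gives only gaseous by-products and does not affect the benzyl ether.

Step 12
Reactants: 14 (2S,3R)-5,7-bis(benzyloxy)-2-[4-(benzyloxy)phenyl]-3-{2-[2,4-bis(benzyloxy)-6-(methoxymethoxy)phenyl]-2-oxoethyl}chroman-4-one; 16 4-(benzyloxy)benzoyl chloride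
Product: 17 (2S,3R)-5,7-bis(benzyloxy)-2-[4-(benzyloxy)phenyl]-3-{1-[2,4-bis(benzyloxy)-6-(methoxymethoxy)phenyl]-3-[4-(benzyloxy)phenyl]-1,3-dioxopropan-2-yl}chroman-4-one (C3'' epimers and enol forms)
Conditions: 16 (1.5 equiv), MgBr2·OEt2 (2.5 equiv), i-Pr2NEt (3 equiv), CH2Cl2, 0 °C → rt
Reagents that add atoms: none
Why: Soft-enolisation C-acylation (magnesium halide plus tertiary amine, the direct ketone-to-1,3-diketone method): the C3'' methylene is deprotonated more easily than the tertiary C3–H, whose enolate could only give a quaternary carbon, the magnesium chelate of the new 1,3-diketone draws the equilibrium forward, and the labile C3'' centre vanishes in step 13.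

Step 13
Reactants: 17 (2S,3R)-5,7-bis(benzyloxy)-2-[4-(benzyloxy)phenyl]-3-{1-[2,4-bis(benzyloxy)-6-(methoxymethoxy)phenyl]-3-[4-(benzyloxy)phenyl]-1,3-dioxopropan-2-yl}chroman-4-one
Product: 19 (2S,3R)-5,7-bis(benzyloxy)-2-[4-(benzyloxy)phenyl]-3-{5,7-bis(benzyloxy)-2-[4-(benzyloxy)phenyl]-4-oxo-4H-chromen-3-yl}chroman-4-one, via free phenol triketone 18 (not isolated)
Conditions: 3 M aq. HCl, i-PrOH–THF, 50 °C
Reagents that add atoms: none
Why: Acid hydrolysis of the aryl MOM acetal frees phenol 18, whose oxygen adds to the aroyl carbonyl C2'' (six-membered hemiketal) and loses water, the classical cyclodehydration of 1-(2-hydroxyaryl)-1,3-diketones to flavones, which should outpace Paal–Knorr furan formation at the electron-rich C4 carbonyl and leaves the benzyl ethers and the thermodynamic trans C2/C3 pair in place.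

Step 14
Reactants: 19 (2S,3R)-5,7-bis(benzyloxy)-2-[4-(benzyloxy)phenyl]-3-{5,7-bis(benzyloxy)-2-[4-(benzyloxy)phenyl]-4-oxo-4H-chromen-3-yl}chroman-4-one
Product: 20 (2S,3R)-5,7-dihydroxy-2-(4-hydroxyphenyl)-3-[5,7-dihydroxy-2-(4-hydroxyphenyl)-4-oxo-4H-chromen-3-yl]chroman-4-one (CNP0208264.1)
Conditions: H2 (1 atm), 10% Pd/C, THF–MeOH, rt; neutral work-up
Reagents that add atoms: none
Why: Catalytic hydrogenolysis of six aryl benzyl ethers, the usual last step for flavanones: the cyclic C2–O1 bond, the tetrasubstituted C2''=C3'' bond and the vinylogous-ester carbonyls react far more slowly, and the absence of acid and base avoids opening of ring C.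

Compound list
1 | 2,4,6-trihydroxybenzaldehyde | O=Cc1c(O)cc(O)cc1O | starting material
2 | 2,4-bis(benzyloxy)-6-hydroxybenzaldehyde | O=Cc1c(O)cc(OCc2ccccc2)cc1OCc1ccccc1 | intermediate
3 | 2,4-bis(benzyloxy)-6-(methoxymethoxy)benzaldehyde | O=Cc1c(OCOC)cc(OCc2ccccc2)cc1OCc1ccccc1 | intermediate
4 | (±)-1-[2,4-bis(benzyloxy)-6-(methoxymethoxy)phenyl]prop-2-en-1-ol | C=CC(O)c1c(OCOC)cc(OCc2ccccc2)cc1OCc1ccccc1 | intermediate
5 | 1-[2,4-bis(benzyloxy)-6-(methoxymethoxy)phenyl]prop-2-en-1-one | C=CC(=O)c1c(OCOC)cc(OCc2ccccc2)cc1OCc1ccccc1 | intermediate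
6 | 4-(benzyloxy)benzaldehyde | O=Cc1ccc(OCc2ccccc2)cc1 | starting material
7 | ethyl (E)-3-[4-(benzyloxy)phenyl]prop-2-enoate | CCOC(=O)/C=C/c1ccc(OCc2ccccc2)cc1 | intermediate
8 | (E)-3-[4-(benzyloxy)phenyl]prop-2-en-1-ol | OC/C=C/c1ccc(OCc2ccccc2)cc1 | intermediate
9 | (E)-3-[4-(benzyloxy)phenyl]prop-2-en-1-yl methyl carbonate | COC(=O)OC/C=C/c1ccc(OCc2ccccc2)cc1 | intermediate
10 | lithium 3,5-bis(benzyloxy)-2-formylphenolate | [Li+].[O-]c1cc(OCc2ccccc2)cc(OCc2ccccc2)c1C=O | intermediate
11 | 2,4-bis(benzyloxy)-6-({(1S)-1-[4-(benzyloxy)phenyl]prop-2-en-1-yl}oxy)benzaldehyde | O=Cc1c(OCc2ccccc2)cc(OCc2ccccc2)cc1O[C@H](c1ccc(OCc2ccccc2)cc1)C=C | intermediate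
12 | 2,4-bis(benzyloxy)-6-({(1S,2E)-1-[4-(benzyloxy)phenyl]-4-[2,4-bis(benzyloxy)-6-(methoxymethoxy)phenyl]-4-oxobut-2-en-1-yl}oxy)benzaldehyde | O=Cc1c(OCc2ccccc2)cc(OCc2ccccc2)cc1O[C@H](c1ccc(OCc2ccccc2)cc1)/C=C/C(=O)c1c(OCOC)cc(OCc2ccccc2)cc1OCc1ccccc1 | intermediate
13 | (2S,3S)-5,7-bis(benzyloxy)-2-[4-(benzyloxy)phenyl]-3-{2-[2,4-bis(benzyloxy)-6-(methoxymethoxy)phenyl]-2-oxoethyl}chroman-4-one (2,3-cis) | O=C1c2c(OCc3ccccc3)cc(OCc3ccccc3)cc2O[C@H](c2ccc(OCc3ccccc3)cc2)[C@@H]1CC(=O)c1c(OCOC)cc(OCc2ccccc2)cc1OCc1ccccc1 | intermediate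
14 | (2S,3R)-5,7-bis(benzyloxy)-2-[4-(benzyloxy)phenyl]-3-{2-[2,4-bis(benzyloxy)-6-(methoxymethoxy)phenyl]-2-oxoethyl}chroman-4-one (2,3-trans) | O=C1c2c(OCc3ccccc3)cc(OCc3ccccc3)cc2O[C@H](c2ccc(OCc3ccccc3)cc2)[C@H]1CC(=O)c1c(OCOC)cc(OCc2ccccc2)cc1OCc1ccccc1 | intermediate
15 | 4-(benzyloxy)benzoic acid | O=C(O)c1ccc(OCc2ccccc2)cc1 | starting material
16 | 4-(benzyloxy)benzoyl chloride | O=C(Cl)c1ccc(OCc2ccccc2)cc1 | intermediate
17 | (2S,3R)-5,7-bis(benzyloxy)-2-[4-(benzyloxy)phenyl]-3-{1-[2,4-bis(benzyloxy)-6-(methoxymethoxy)phenyl]-3-[4-(benzyloxy)phenyl]-1,3-dioxopropan-2-yl}chroman-4-one | O=C1c2c(OCc3ccccc3)cc(OCc3ccccc3)cc2O[C@H](c2ccc(OCc3ccccc3)cc2)[C@H]1C(C(=O)c1ccc(OCc2ccccc2)cc1)C(=O)c1c(OCOC)cc(OCc2ccccc2)cc1OCc1ccccc1 | intermediate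
18 | (2S,3R)-5,7-bis(benzyloxy)-2-[4-(benzyloxy)phenyl]-3-{1-[2,4-bis(benzyloxy)-6-hydroxyphenyl]-3-[4-(benzyloxy)phenyl]-1,3-dioxopropan-2-yl}chroman-4-one | O=C1c2c(OCc3ccccc3)cc(OCc3ccccc3)cc2O[C@H](c2ccc(OCc3ccccc3)cc2)[C@H]1C(C(=O)c1ccc(OCc2ccccc2)cc1)C(=O)c1c(O)cc(OCc2ccccc2)cc1OCc1ccccc1 | intermediate
19 | (2S,3R)-5,7-bis(benzyloxy)-2-[4-(benzyloxy)phenyl]-3-{5,7-bis(benzyloxy)-2-[4-(benzyloxy)phenyl]-4-oxo-4H-chromen-3-yl}chroman-4-one | O=C1c2c(OCc3ccccc3)cc(OCc3ccccc3)cc2O[C@H](c2ccc(OCc3ccccc3)cc2)[C@H]1c1c(-c2ccc(OCc3ccccc3)cc2)oc2cc(OCc3ccccc3)cc(OCc3ccccc3)c2c1=O | intermediate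
20 | (2S,3R)-5,7-dihydroxy-2-(4-hydroxyphenyl)-3-[5,7-dihydroxy-2-(4-hydroxyphenyl)-4-oxo-4H-chromen-3-yl]chroman-4-one | O=C1c2c(O)cc(O)cc2O[C@H](c2ccc(O)cc2)[C@H]1c1c(-c2ccc(O)cc2)oc2cc(O)cc(O)c2c1=O | target

Total step count: 14.
Longest linear sequence: 9 steps (steps 5, 6, 7, 8, 9, 10, 12, 13, 14; the branch 1, 2, 3, 4, 9, 10, 12, 13, 14 is equally long).

Steps most likely to fail

Step 10. The acyl-anion equivalent may form too slowly at a formyl group that is electron-rich and flanked by two oxygens. Migration of the enone double bond towards C2 (with loss of the C2 configuration) or aerobic oxidation of the aldehyde could then overtake ring closure. The fallback makes the same C3–C4 bond with an acyl radical under neutral, base-free conditions; it sets out from 12 and returns at 14. Pinnick oxidation of 12 (NaClO2, NaH2PO4, 2-methyl-2-butene, t-BuOH–H2O) should give the carboxylic acid F1. Premixed N-(phenylseleno)phthalimide and Bu3P (CH2Cl2, −20 °C) should convert this into the Se-phenyl selenoester F2. Bu3SnH with Et3B/air (benzene, rt) then generates the aroyl radical, which closes 6-exo-trig onto C3. The resulting α-keto radical is reduced by the stannane to 14, and any 13 is equilibrated with amine as in step 10.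

Step 12. Enolisation at C3 may compete with enolisation at C3''. That would lead to O-acylation, or to retro-oxa-Michael opening of ring C with erosion of the C2 configuration, and the crowded C3'' may also acylate only slowly. The fallback delivers the acyl group intramolecularly; it sets out from 14 and returns at 18. Aqueous HCl in i-PrOH–THF removes the MOM group to give the 2-hydroxyaryl ketone F3. Acid chloride 16 with Et3N and catalytic DMAP (CH2Cl2, 0 °C) esterifies the phenol to the aryl 4-(benzyloxy)benzoate F4. LiN(SiMe3)2 (2.5 equiv, THF, −78 → −20 °C) then triggers a Baker–Venkataraman O→C acyl shift. Only the C3'' enolate can reach the ester through a six-membered transition state, so 18 results, and it closes to 19 under the acid of step 13.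

Step 8. The chelated, stabilised aryloxide may react sluggishly. The doubly activated (benzylic and allylic) aryl ether may also re-ionise on the metal, which would erode both the branched selectivity and the enantiomeric purity. The fallback forms the aryl–O1 bond, not O1–C2, by nucleophilic aromatic substitution; it sets out from 6 and returns at 11.
- CH2=CHMgBr adds to 6 to give racemic 1-[4-(benzyloxy)phenyl]prop-2-en-1-ol F5.
- Kinetic resolution with immobilised Candida antarctica lipase B and vinyl acetate (MTBE, rt) leaves the (S)-alcohol F6 and removes the antipode as the (R)-acetate F7.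
- Separately, commercial 2,4,6-trifluorobenzaldehyde and BnOH/NaH (2 equiv, THF–DMF, 0 °C) give 2,4-bis(benzyloxy)-6-fluorobenzaldehyde F8.
- The sodium alkoxide of F6 (NaH, DMF, 0 °C → rt) displaces the fluoride ortho to the formyl group of F8. The C2–O bond is never broken, so the configuration is retained and 11 results.

Further compounds
F1 | step 10 | 2,4-bis(benzyloxy)-6-({(1S,2E)-1-[4-(benzyloxy)phenyl]-4-[2,4-bis(benzyloxy)-6-(methoxymethoxy)phenyl]-4-oxobut-2-en-1-yl}oxy)benzoic acid | O=C(O)c1c(OCc2ccccc2)cc(OCc2ccccc2)cc1O[C@H](c1ccc(OCc2ccccc2)cc1)/C=C/C(=O)c1c(OCOC)cc(OCc2ccccc2)cc1OCc1ccccc1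
F2 | step 10 | Se-phenyl 2,4-bis(benzyloxy)-6-({(1S,2E)-1-[4-(benzyloxy)phenyl]-4-[2,4-bis(benzyloxy)-6-(methoxymethoxy)phenyl]-4-oxobut-2-en-1-yl}oxy)benzenecarboselenoate | O=C([Se]c1ccccc1)c1c(OCc2ccccc2)cc(OCc2ccccc2)cc1O[C@H](c1ccc(OCc2ccccc2)cc1)/C=C/C(=O)c1c(OCOC)cc(OCc2ccccc2)cc1OCc1ccccc1
F3 | step 12 | (2S,3R)-5,7-bis(benzyloxy)-2-[4-(benzyloxy)phenyl]-3-{2-[2,4-bis(benzyloxy)-6-hydroxyphenyl]-2-oxoethyl}chroman-4-one | O=C1c2c(OCc3ccccc3)cc(OCc3ccccc3)cc2O[C@H](c2ccc(OCc3ccccc3)cc2)[C@H]1CC(=O)c1c(O)cc(OCc2ccccc2)cc1OCc1ccccc1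
F4 | step 12 | 3,5-bis(benzyloxy)-2-({(2S,3R)-5,7-bis(benzyloxy)-2-[4-(benzyloxy)phenyl]-4-oxochroman-3-yl}acetyl)phenyl 4-(benzyloxy)benzoate | O=C1c2c(OCc3ccccc3)cc(OCc3ccccc3)cc2O[C@H](c2ccc(OCc3ccccc3)cc2)[C@H]1CC(=O)c1c(OC(=O)c2ccc(OCc3ccccc3)cc2)cc(OCc2ccccc2)cc1OCc1ccccc1
F5 | step 8 | (±)-1-[4-(benzyloxy)phenyl]prop-2-en-1-ol | C=CC(O)c1ccc(OCc2ccccc2)cc1
F6 | step 8 | (S)-1-[4-(benzyloxy)phenyl]prop-2-en-1-ol | O[C@H](c1ccc(OCc2ccccc2)cc1)C=C
F7 | step 8 | (R)-1-[4-(benzyloxy)phenyl]prop-2-en-1-yl acetate | CC(=O)O[C@@H](c1ccc(OCc2ccccc2)cc1)C=C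
F8 | step 8 | 2,4-bis(benzyloxy)-6-fluorobenzaldehyde | O=Cc1c(F)cc(OCc2ccccc2)cc1OCc1ccccc1
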